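## Retrosynthetic overview

1. The last C–C bond is C4′–C5′ of the side chain. It is made by B-alkyl Suzuki–Miyaura coupling of a homofarnesyl borane, from (2E,6E)-farnesol with two E double bonds bought, with an (E)-alkenyl iodide that carries the ring.
2. The alkenyl iodide goes back to a cis-2-(6-oxocyclohexyl)acetate. The ketone becomes C4=CH2, and the ester carbon C2′ becomes CH2I, then but-3-ynyl, then the E-C3′=C4′ iodide by methylalumination and iodination.
3. The plan rests on one feature of the single six-membered ring (C1 carbinol, C2 CMe2, C3 chain-bearing CH, C4 methylidene carbon, C5, C6). The atoms C6–C1(O)–C2(CH3)2–C3 are the whole carbon skeleton of (R)-pantolactone, with C1 already in the required absolute sense, and C4 next to C3 can sit at the acyl level.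
4. The only ring is closed at C3–C4. A C4 acyl radical, made from the aldehyde by photocatalytic hydrogen abstraction, adds 6-exo to C3, the β-carbon of an enoate whose α-carbon and ester carbon are C1′ and C2′. C1 directs C3.
5. The open-chain aldehyde enoate is built on pantolactone by a lactol Wittig reaction (C5, and C4 as a Weinreb amide) and a Horner–Wadsworth–Emmons reaction (C1′, C2′).

Key step: step 8

Remark on descriptors: the carbinol carbon is R in 1–3 and S from 5 onwards. This is only because the former carbonyl carbon C6 falls below C2 in CIP rank; no bond at this centre is touched.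
Assumption: isomerically pure (2E,6E)-farnesol is used, so the two remote trisubstituted double bonds are taken over unchanged.

## Route

Step 1
Reactants: 1 (R)-pantolactone
Product: 2 (3R)-3-[(tert-butyldimethylsilyl)oxy]-4,4-dimethyloxolan-2-one
Conditions: TBSCl, imidazole, DMF, rt → 40 °C
Reagents that add atoms: tert-butyldimethylsilyl chloride, CC(C)(C)[Si](C)(C)Cl
Why: Imidazole-promoted silylation of the hindered α-hydroxy lactone leaves the stereocentre (future C1) untouched and installs the bulky ether that later acts as the equatorial anchor of the ring closure.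

Step 2
Reactants: 2 (3R)-3-[(tert-butyldimethylsilyl)oxy]-4,4-dimethyloxolan-2-one
Product: 3 (3R)-3-[(tert-butyldimethylsilyl)oxy]-4,4-dimethyloxolan-2-ol (anomer mixture)
Conditions: i-Bu2AlH (1.1 equiv), CH2Cl2, −78 °C; MeOH, aq. potassium sodium tartrate
Reagents that add atoms: none
Why: Partial lactone reduction with i-Bu2AlH stops at the aluminium hemiacetal at low temperature, and the gem-dimethyl group holds the product in the closed lactol form.

Step 3
Reactants: 3 (3R)-3-[(tert-butyldimethylsilyl)oxy]-4,4-dimethyloxolan-2-ol; 4 N-methoxy-N-methyl-2-(triphenylphosphoranylidene)acetamide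
Product: 5 (2E,4S)-4-[(tert-butyldimethylsilyl)oxy]-6-hydroxy-N-methoxy-N,5,5-trimethylhex-2-enamide
Conditions: 4 (1.5 equiv), PhCO2H (10 mol %), toluene, 90 °C
Reagents that add atoms: ylide 4, CON(C)C(=O)C=P(c1ccccc1)(c1ccccc1)c1ccccc1
Why: Wittig olefination of the lactol through its open hydroxy aldehyde adds C5 and C4 with a stabilised, essentially neutral ylide, so no alkoxide arises that could shift the silyl group to the neopentyl oxygen or epimerise C1, and the alkene geometry does not matter because the alkene is hydrogenated next.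

Step 4
Reactants: 5 (2E,4S)-4-[(tert-butyldimethylsilyl)oxy]-6-hydroxy-N-methoxy-N,5,5-trimethylhex-2-enamide
Product: 6 (4S)-4-[(tert-butyldimethylsilyl)oxy]-6-hydroxy-N-methoxy-N,5,5-trimethylhexanamide
Conditions: H2 (1 atm), Pd/C, EtOAc, rt
Reagents that add atoms: none
Why: Heterogeneous catalytic hydrogenation saturates the disubstituted conjugated alkene (C5–C6), while the silyl ether and the N–O bond survive at atmospheric pressure in a neutral solvent.

Step 5
Reactants: 6 (4S)-4-[(tert-butyldimethylsilyl)oxy]-6-hydroxy-N-methoxy-N,5,5-trimethylhexanamide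
Product: 7 (4S)-4-[(tert-butyldimethylsilyl)oxy]-N-methoxy-N,5,5-trimethyl-6-oxohexanamide
Conditions: Dess–Martin periodinane, CH2Cl2, 0 °C → rt
Reagents that add atoms: none
Why: Dess–Martin oxidation handles neopentyl primary alcohols well and gives an aldehyde (C3) that has no α-hydrogen, so it can neither enolise nor eliminate the β-silyloxy group.

Step 6
Reactants: 7 (4S)-4-[(tert-butyldimethylsilyl)oxy]-N-methoxy-N,5,5-trimethyl-6-oxohexanamide; 8 tert-butyl diethylphosphonoacetate
Product: 9 tert-butyl (2E,5S)-5-[(tert-butyldimethylsilyl)oxy]-8-[methoxy(methyl)amino]-4,4-dimethyl-8-oxooct-2-enoate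
Conditions: 8, NaH, THF, 0 °C; then 7, 0 °C → rt
Reagents that add atoms: phosphonate 8, CCOP(=O)(OCC)CC(=O)OC(C)(C)C
Why: The Horner–Wadsworth–Emmons reaction of a pre-formed phosphonoacetate anion with an α-quaternary aldehyde should be E-selective for steric reasons and brings in C1′ and C2′.

Step 7
Reactants: 9 tert-butyl (2E,5S)-5-[(tert-butyldimethylsilyl)oxy]-8-[methoxy(methyl)amino]-4,4-dimethyl-8-oxooct-2-enoate
Product: 10 tert-butyl (2E,5S)-5-[(tert-butyldimethylsilyl)oxy]-4,4-dimethyl-8-oxooct-2-enoate
Conditions: i-Bu2AlH (1.05 equiv), THF, −78 °C; aq. potassium sodium tartrate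
Reagents that add atoms: none
Why: Weinreb amide reduction runs through a chelated tetrahedral intermediate that forms faster than hydride attack on the conjugated tert-butyl ester, and it releases the C4 aldehyde only on work-up, without any acid that could harm the silyl ether or the ester.

Step 8
Reactants: 10 tert-butyl (2E,5S)-5-[(tert-butyldimethylsilyl)oxy]-4,4-dimethyl-8-oxooct-2-enoate
Product: 13 tert-butyl 2-[(1S,3S)-3-[(tert-butyldimethylsilyl)oxy]-2,2-dimethyl-6-oxocyclohexyl]acetate (cis), via acyl radical 11 (not isolated), via ester-stabilised radical 12 (not isolated)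
Conditions: (Bu4N)4[W10O32] (4 mol %), MeCN (0.02 M), 390 nm LEDs, Ar, 20 °C
Reagents that add atoms: none
Why: Excited decatungstate removes the formyl hydrogen of 10, the weakest and most hydridic C–H (its only activated rival, C1–H, is buried between the silyl group and the quaternary carbon); the nucleophilic σ-acyl radical 11 then adds to the electron-poor β-carbon C3, and the electrophilic radical 12 takes the hydrogen back from the reduced polyoxometalate, so the step is redox-neutral. The closest known reactions are the decatungstate-photocatalysed hydroacylation of acrylates and related acceptors by aliphatic aldehydes, and the 6-exo cyclisations of acyl radicals made from selenoesters or from alkenals under thiol catalysis. The cyclohexanone ring closes 6-exo-trig, whereas 7-endo attack at the α-carbon is mismatched in polarity and would leave an unstabilised radical. The new stereocentre C3 is controlled by C1 through a chair-like transition state with the silyloxy group and the enoate arm both pseudo-equatorial, which should give the cis (1S,3S) ketone; since C3 is α to the ketone and the diequatorial isomer is expected to be the more stable one, any trans material can be recycled with DBU. Cyclisation must outrun loss of CO, intermolecular addition and trapping by oxygen: a primary acyl radical decarbonylates slowly at 20 °C, the gem-dimethyl group at C2 brings the reacting ends together, and dilution under argon holds back the bimolecular paths.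

Step 9
Reactants: 13 tert-butyl 2-[(1S,3S)-3-[(tert-butyldimethylsilyl)oxy]-2,2-dimethyl-6-oxocyclohexyl]acetate
Product: 14 tert-butyl 2-[(1R,3S)-3-[(tert-butyldimethylsilyl)oxy]-2,2-dimethyl-6-methylidenecyclohexyl]acetate
Conditions: Zn, CH2Br2, TiCl4 (reagent pre-formed in THF, −40 → 5 °C), CH2Cl2, 0 °C → rt
Reagents that add atoms: dibromomethane, BrCBr
Why: The Lombardo methylenation uses a non-basic gem-dimetallic reagent that attacks ketones but not esters, so C4=CH2 is installed without enolisation and the configuration at C3 is locked (the descriptor changes to R by rank only).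

Step 10
Reactants: 14 tert-butyl 2-[(1R,3S)-3-[(tert-butyldimethylsilyl)oxy]-2,2-dimethyl-6-methylidenecyclohexyl]acetate
Product: 15 2-[(1R,3S)-3-[(tert-butyldimethylsilyl)oxy]-2,2-dimethyl-6-methylidenecyclohexyl]ethan-1-ol
Conditions: LiAlH4, Et2O, 0 °C → rt
Reagents that add atoms: none
Why: Hydride reduction of the ester takes C2′ to the alcohol level and leaves the silyl ether and the isolated alkene alone.

Step 11
Reactants: 15 2-[(1R,3S)-3-[(tert-butyldimethylsilyl)oxy]-2,2-dimethyl-6-methylidenecyclohexyl]ethan-1-ol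
Product: 16 tert-butyl{[(1S,3R)-3-(2-iodoethyl)-2,2-dimethyl-4-methylidenecyclohexyl]oxy}dimethylsilane
Conditions: PPh3, imidazole, I2 (premixed), CH2Cl2, 0 °C; then 15
Reagents that add atoms: iodine, II
Why: Appel-type iodination of the primary alcohol proceeds through the alkoxyphosphonium salt, and premixing the reagents leaves no free iodine that could start iodoetherification of the pentenol-type hydroxy alkene.

Step 12
Reactants: 16 tert-butyl{[(1S,3R)-3-(2-iodoethyl)-2,2-dimethyl-4-methylidenecyclohexyl]oxy}dimethylsilane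
Product: 17 {[(1S,3R)-3-(but-3-yn-1-yl)-2,2-dimethyl-4-methylidenecyclohexyl]oxy}(tert-butyl)dimethylsilane
Conditions: LiC≡CH·H2NCH2CH2NH2, DMSO, rt
Reagents that add atoms: lithium acetylide–ethylenediamine complex, [Li]C#C.NCCN
Why: SN2 alkylation of lithium acetylide by an unbranched primary iodide in DMSO is a standard terminal alkyne synthesis, and the hindered silyl ether tolerates it.

Step 13
Reactants: 17 {[(1S,3R)-3-(but-3-yn-1-yl)-2,2-dimethyl-4-methylidenecyclohexyl]oxy}(tert-butyl)dimethylsilane
Product: 19 tert-butyl{[(1S,3R)-3-[(3E)-4-iodo-3-methylbut-3-en-1-yl]-2,2-dimethyl-4-methylidenecyclohexyl]oxy}dimethylsilane, via alkenyl(dimethyl)alane 18 (not isolated)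
Conditions: AlMe3, Cp2ZrCl2 (25 mol %), CH2Cl2, 0 °C → rt; then I2, THF, −30 → 0 °C
Reagents that add atoms: trimethylaluminium, C[Al](C)C; iodine, II
Why: Negishi zirconium-catalysed methylalumination adds CH3 and Al syn across the terminal alkyne with Al at the terminus, and iodinolysis with retention sets the E-C3′=C4′ bond, while the 1,1-disubstituted ring alkene is inert to the reagent.

Step 14
Reactants: 20 (2E,6E)-farnesol
Product: 21 (2E,6E)-farnesal
Conditions: MnO2 (activated, excess), CH2Cl2, rt
Reagents that add atoms: none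
Why: MnO2 oxidises the allylic alcohol selectively under neutral conditions, so the E geometry of the conjugated double bond should be kept.

Step 15
Reactants: 21 (2E,6E)-farnesal
Product: 22 (3E,7E)-4,8,12-trimethyltrideca-1,3,7,11-tetraene
Conditions: Ph3PCH3Br, n-BuLi, THF, 0 °C; then 21, −78 °C → rt
Reagents that add atoms: methyltriphenylphosphonium bromide, C[P+](c1ccccc1)(c1ccccc1)c1ccccc1.[Br-]
Why: Wittig methylenation of the enal gives the terminal diene unit, and addition of the aldehyde in the cold limits γ-deprotonation and loss of geometry.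

Step 16
Reactants: 19 tert-butyl{[(1S,3R)-3-[(3E)-4-iodo-3-methylbut-3-en-1-yl]-2,2-dimethyl-4-methylidenecyclohexyl]oxy}dimethylsilane; 22 (3E,7E)-4,8,12-trimethyltrideca-1,3,7,11-tetraene
Product: 24 O-(tert-butyldimethylsilyl)achilleol A, via B-homofarnesyl-9-BBN 23 (not isolated)
Conditions: 22 (1.3 equiv), 9-BBN-H (1.2 equiv), THF, 0 °C → rt; then 19, Pd(dppf)Cl2·CH2Cl2 (5 mol %), AsPh3 (10 mol %), Cs2CO3, DMF/H2O, rt
Reagents that add atoms: 9-borabicyclo[3.3.1]nonane, B1C2CCCC1CCC2 (its boryl group is found in 23 only; 24 keeps only its hydrogen)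
Why: 9-BBN-H adds only to the monosubstituted terminal double bond of 22, and the B-alkyl Suzuki–Miyaura coupling of 23 with 19 at zerovalent palladium forms C4′–C5′ with retention of the E geometry, the tetraene being kept in excess over B–H so that no hydride is left for the ring methylidene group.

Step 17
Reactants: 24 O-(tert-butyldimethylsilyl)achilleol A
Product: 25 achilleol A
Conditions: Bu4NF, THF, 50 °C
Reagents that add atoms: none
Why: Fluoride-induced desilylation frees the hindered C1 hydroxyl under non-acidic conditions, which the acid-sensitive polyene and the exocyclic alkene tolerate.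

## Compound list

1 | (R)-pantolactone, (3R)-3-hydroxy-4,4-dimethyloxolan-2-one | CC1(C)COC(=O)[C@@H]1O | starting material
2 | (3R)-3-[(tert-butyldimethylsilyl)oxy]-4,4-dimethyloxolan-2-one | CC1(C)COC(=O)[C@@H]1O[Si](C)(C)C(C)(C)C | intermediate
3 | (3R)-3-[(tert-butyldimethylsilyl)oxy]-4,4-dimethyloxolan-2-ol (anomer mixture) | CC1(C)COC(O)[C@@H]1O[Si](C)(C)C(C)(C)C | intermediate
4 | N-methoxy-N-methyl-2-(triphenylphosphoranylidene)acetamide | CON(C)C(=O)C=P(c1ccccc1)(c1ccccc1)c1ccccc1 | starting material
5 | (2E,4S)-4-[(tert-butyldimethylsilyl)oxy]-6-hydroxy-N-methoxy-N,5,5-trimethylhex-2-enamide | CON(C)C(=O)/C=C/[C@H](O[Si](C)(C)C(C)(C)C)C(C)(C)CO | intermediate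
6 | (4S)-4-[(tert-butyldimethylsilyl)oxy]-6-hydroxy-N-methoxy-N,5,5-trimethylhexanamide | CON(C)C(=O)CC[C@H](O[Si](C)(C)C(C)(C)C)C(C)(C)CO | intermediate
7 | (4S)-4-[(tert-butyldimethylsilyl)oxy]-N-methoxy-N,5,5-trimethyl-6-oxohexanamide | CON(C)C(=O)CC[C@H](O[Si](C)(C)C(C)(C)C)C(C)(C)C=O | intermediate
8 | tert-butyl diethylphosphonoacetate | CCOP(=O)(OCC)CC(=O)OC(C)(C)C | starting material
9 | tert-butyl (2E,5S)-5-[(tert-butyldimethylsilyl)oxy]-8-[methoxy(methyl)amino]-4,4-dimethyl-8-oxooct-2-enoate | CON(C)C(=O)CC[C@H](O[Si](C)(C)C(C)(C)C)C(C)(C)/C=C/C(=O)OC(C)(C)C | intermediate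
10 | tert-butyl (2E,5S)-5-[(tert-butyldimethylsilyl)oxy]-4,4-dimethyl-8-oxooct-2-enoate | O=CCC[C@H](O[Si](C)(C)C(C)(C)C)C(C)(C)/C=C/C(=O)OC(C)(C)C | intermediate
11 | C4 acyl radical derived from 10 | O=[C]CC[C@H](O[Si](C)(C)C(C)(C)C)C(C)(C)/C=C/C(=O)OC(C)(C)C | intermediate
12 | cyclised C1′ radical α to the ester | O=C1CC[C@H](O[Si](C)(C)C(C)(C)C)C(C)(C)[C@@H]1[CH]C(=O)OC(C)(C)C | intermediate
13 | tert-butyl 2-[(1S,3S)-3-[(tert-butyldimethylsilyl)oxy]-2,2-dimethyl-6-oxocyclohexyl]acetate (cis) | O=C1CC[C@H](O[Si](C)(C)C(C)(C)C)C(C)(C)[C@@H]1CC(=O)OC(C)(C)C | intermediate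
14 | tert-butyl 2-[(1R,3S)-3-[(tert-butyldimethylsilyl)oxy]-2,2-dimethyl-6-methylidenecyclohexyl]acetate | C=C1CC[C@H](O[Si](C)(C)C(C)(C)C)C(C)(C)[C@@H]1CC(=O)OC(C)(C)C | intermediate
15 | 2-[(1R,3S)-3-[(tert-butyldimethylsilyl)oxy]-2,2-dimethyl-6-methylidenecyclohexyl]ethan-1-ol | C=C1CC[C@H](O[Si](C)(C)C(C)(C)C)C(C)(C)[C@@H]1CCO | intermediate
16 | tert-butyl{[(1S,3R)-3-(2-iodoethyl)-2,2-dimethyl-4-methylidenecyclohexyl]oxy}dimethylsilane | C=C1CC[C@H](O[Si](C)(C)C(C)(C)C)C(C)(C)[C@@H]1CCI | intermediate
17 | {[(1S,3R)-3-(but-3-yn-1-yl)-2,2-dimethyl-4-methylidenecyclohexyl]oxy}(tert-butyl)dimethylsilane | C=C1CC[C@H](O[Si](C)(C)C(C)(C)C)C(C)(C)[C@@H]1CCC#C | intermediate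
18 | (E)-alkenyl(dimethyl)alane from methylalumination of 17 | C=C1CC[C@H](O[Si](C)(C)C(C)(C)C)C(C)(C)[C@@H]1CC/C(C)=C/[Al](C)C | intermediate
19 | tert-butyl{[(1S,3R)-3-[(3E)-4-iodo-3-methylbut-3-en-1-yl]-2,2-dimethyl-4-methylidenecyclohexyl]oxy}dimethylsilane | C=C1CC[C@H](O[Si](C)(C)C(C)(C)C)C(C)(C)[C@@H]1CC/C(C)=C/I | intermediate
20 | (2E,6E)-farnesol | OC/C=C(\C)CC/C=C(\C)CCC=C(C)C | starting material
21 | (2E,6E)-farnesal | O=C/C=C(\C)CC/C=C(\C)CCC=C(C)C | intermediate
22 | (3E,7E)-4,8,12-trimethyltrideca-1,3,7,11-tetraene | C=C/C=C(\C)CC/C=C(\C)CCC=C(C)C | intermediate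
23 | 9-[(3E,7E)-4,8,12-trimethyltrideca-3,7,11-trien-1-yl]-9-borabicyclo[3.3.1]nonane | B1(C2CCCC1CCC2)CC/C=C(\C)CC/C=C(\C)CCC=C(C)C | intermediate
24 | O-(tert-butyldimethylsilyl)achilleol A | C=C1CC[C@H](O[Si](C)(C)C(C)(C)C)C(C)(C)[C@@H]1CC/C(C)=C/CC/C=C(\C)CC/C=C(\C)CCC=C(C)C | intermediate
25 | achilleol A, (1S,3R)-2,2-dimethyl-4-methylidene-3-[(3E,7E,11E)-3,8,12,16-tetramethylheptadeca-3,7,11,15-tetraen-1-yl]cyclohexan-1-ol | C=C1CC[C@H](O)C(C)(C)[C@@H]1CC/C(C)=C/CC/C=C(\C)CC/C=C(\C)CCC=C(C)C | target

## Step count and risks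

Total step count: 17. Longest linear sequence: 15 (steps 1–13, 16, 17). Steps 14 and 15 form the side branch.

### Steps most likely to fail

**1. Step 8.**
- What may go wrong: addition of the acyl radical to a β-carbon that sits next to a quaternary centre may be too slow. Loss of CO followed by five-membered ring closure, hydrogen abstraction at other C–H bonds, or oligomerisation could then take over. Facial selectivity at C3 may also be poor.
- Fallback: it sets out from 10 and replaces the neutral acyl radical by a ketyl radical anion, which cannot decarbonylate.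
  - SmI2 (2.5 equiv) in THF/t-BuOH at −78 → 0 °C should bring about the well-known reductive aldehyde–enoate cyclisation, again 6-exo-trig at C3–C4. It should give tert-butyl 2-[(1S,3S)-3-[(tert-butyldimethylsilyl)oxy]-6-hydroxy-2,2-dimethylcyclohexyl]acetate F1, whose carbinol configuration at C4 is of no consequence.
  - Dess–Martin oxidation of the new secondary alcohol, followed if needed by equilibration of C3 with DBU, comes back to the route at 13.

**2. Step 3.**
- What may go wrong: the gem-dimethyl group may hold the lactol closed so firmly that a stabilised ylide finds too little open aldehyde. The freed neopentyl hydroxyl may also add back in conjugate fashion to the unsaturated amide.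
- Fallback: it sets out from 3, uses a reactive one-carbon ylide, makes silyl migration harmless, and brings in C4 as carbon monoxide.
  - Ph3P=CH2 (from Ph3PCH3Br and n-BuLi, THF, 0 °C) should give (3S)-3-[(tert-butyldimethylsilyl)oxy]-2,2-dimethylpent-4-en-1-ol F2. It may be mixed with its silyl-shifted isomer (3S)-5-[(tert-butyldimethylsilyl)oxy]-4,4-dimethylpent-1-en-3-ol F3.
  - TBSOTf and 2,6-lutidine converge both to (3S)-3,5-bis[(tert-butyldimethylsilyl)oxy]-4,4-dimethylpent-1-ene F4.
  - HF·pyridine in THF/pyridine at 0 °C frees only the primary oxygen and returns pure F2.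
  - Dess–Martin oxidation gives (3S)-3-[(tert-butyldimethylsilyl)oxy]-2,2-dimethylpent-4-enal F5.
  - The Horner–Wadsworth–Emmons reaction with 8 gives tert-butyl (2E,5S)-5-[(tert-butyldimethylsilyl)oxy]-4,4-dimethylhepta-2,6-dienoate F6.
  - Linear-selective hydroformylation of the monosubstituted alkene (Rh(acac)(CO)2, Xantphos, CO/H2 10 bar, toluene, 70 °C) leaves the hindered enoate alone and comes back to the route at 10.

**3. Step 9.**
- What may go wrong: attack at the carbonyl group may be sluggish because the axial methyl group of C2 shields it. The Lewis-acidic titanium species may cleave the tert-butyl ester, or enolisation may compete.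
- Fallback: it sets out from 13 and splits the olefination into addition and elimination (cerium-modified Peterson olefination).
  - Me3SiCH2Li with CeCl3 in THF at −78 °C, a small and weakly basic nucleophile, should give tert-butyl 2-[(1S,3S)-3-[(tert-butyldimethylsilyl)oxy]-6-hydroxy-2,2-dimethyl-6-[(trimethylsilyl)methyl]cyclohexyl]acetate F7.
  - LiAlH4 reduces the ester to (2S,4S)-4-[(tert-butyldimethylsilyl)oxy]-2-(2-hydroxyethyl)-3,3-dimethyl-1-[(trimethylsilyl)methyl]cyclohexan-1-ol F8. Any intramolecular acyl transfer to the new tertiary alkoxide is harmless, since reduction leads to the same diol.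
  - KH in THF triggers the syn elimination of the β-hydroxysilane, and the sequence comes back to the route at 15.

## Further compounds

F1 | step 8 | tert-butyl 2-[(1S,3S)-3-[(tert-butyldimethylsilyl)oxy]-6-hydroxy-2,2-dimethylcyclohexyl]acetate (C6 epimers) | OC1CC[C@H](O[Si](C)(C)C(C)(C)C)C(C)(C)[C@@H]1CC(=O)OC(C)(C)C
F2 | step 3 | (3S)-3-[(tert-butyldimethylsilyl)oxy]-2,2-dimethylpent-4-en-1-ol | C=C[C@H](O[Si](C)(C)C(C)(C)C)C(C)(C)CO
F3 | step 3 | (3S)-5-[(tert-butyldimethylsilyl)oxy]-4,4-dimethylpent-1-en-3-ol | C=C[C@H](O)C(C)(C)CO[Si](C)(C)C(C)(C)C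
F4 | step 3 | (3S)-3,5-bis[(tert-butyldimethylsilyl)oxy]-4,4-dimethylpent-1-ene | C=C[C@H](O[Si](C)(C)C(C)(C)C)C(C)(C)CO[Si](C)(C)C(C)(C)C
F5 | step 3 | (3S)-3-[(tert-butyldimethylsilyl)oxy]-2,2-dimethylpent-4-enal | C=C[C@H](O[Si](C)(C)C(C)(C)C)C(C)(C)C=O
F6 | step 3 | tert-butyl (2E,5S)-5-[(tert-butyldimethylsilyl)oxy]-4,4-dimethylhepta-2,6-dienoate | C=C[C@H](O[Si](C)(C)C(C)(C)C)C(C)(C)/C=C/C(=O)OC(C)(C)C
F7 | step 9 | tert-butyl 2-[(1S,3S)-3-[(tert-butyldimethylsilyl)oxy]-6-hydroxy-2,2-dimethyl-6-[(trimethylsilyl)methyl]cyclohexyl]acetate (C6 epimers) | C[Si](C)(C)CC1(O)CC[C@H](O[Si](C)(C)C(C)(C)C)C(C)(C)[C@@H]1CC(=O)OC(C)(C)C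
F8 | step 9 | (2S,4S)-4-[(tert-butyldimethylsilyl)oxy]-2-(2-hydroxyethyl)-3,3-dimethyl-1-[(trimethylsilyl)methyl]cyclohexan-1-ol (C1 epimers) | C[Si](C)(C)CC1(O)CC[C@H](O[Si](C)(C)C(C)(C)C)C(C)(C)[C@@H]1CCO
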